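## Retrosynthetic overview
1. C12–C13: the 2-substituted butadiene is attached last, by B-alkyl Suzuki coupling of chloroprene with the borane of a C9-vinyl decalin.
2. Key step, C4–C5 then C9–C10: ring A and then ring B form in one operation from an open chain. Cp2TiCl opens a C4–C18 oxirane, which frees 18-OH. The tertiary radical closes 6-endo, then 6-exo, and loss of a C12 acetate leaves the vinyl group.
3. The chain already carries the C6 acetate and the C8 tertiary carbinol (6R,8S). These two centres set C4, C5, C9 and C10.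
4. C1–C10: B-alkyl Suzuki coupling of 2-allyl-2-methyloxirane with an E vinyl iodide triol.
5. C8–CH3 and C6–C7: 1,3-controlled MeMgBr addition, preceded by an Ipc2BCl aldol of (E)-3-iodobut-2-enal with (E)-4-oxopent-2-enyl acetate.

Assumption: positions use labdane numbering, and the target is the ent-labdane (4S,5S,6R,8S,9S,10R). The oxirane carbon (future C4) of 12–15 is a 1:1 epimer mixture and is left open in the SMILES, because step 9 turns it into a planar radical.

## Route

Step 1
Reactants: 1 but-2-yn-1-ol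
Product: 3 (E)-3-iodobut-2-en-1-ol, via alkenylzirconocene chloride 2 (not isolated)
Conditions: i-Bu2AlH (1.0 equiv), THF, 0 °C; Cp2ZrCl2 (1.2 equiv) + i-Bu2AlH (1.2 equiv), 0 °C to rt; I2, −78 °C; 1 M HCl
Reagents that add atoms: iodine, [I][I]
Why: Hydrozirconation–iodinolysis: Cp2ZrHCl adds syn to the O-aluminated alkynol with Zr on the methyl-bearing carbon, far from the bulky O–Al(i-Bu)2 group, and I2 cleaves C–Zr with retention, so iodine ends trans to CH2OH.

Step 2
Reactants: 3 (E)-3-iodobut-2-en-1-ol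
Product: 4 (E)-3-iodobut-2-enal
Conditions: activated MnO2 (15 equiv), CH2Cl2, rt, dark
Reagents that add atoms: none
Why: Neutral MnO2 oxidation of an allylic alcohol leaves the vinyl iodide and its geometry untouched.

Step 3
Reactants: 5 but-3-en-2-one, 6 allyl acetate
Product: 7 (E)-4-oxopent-2-en-1-yl acetate
Conditions: second-generation Hoveyda–Grubbs catalyst (2 mol %), 5 (3 equiv), CH2Cl2, 40 °C
Reagents that add atoms: none
Why: Olefin cross-metathesis of an electron-poor enone with a terminal allylic acetate favours the cross product and gives the E enone while ethene escapes.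

Step 4
Reactants: 7 (E)-4-oxopent-2-en-1-yl acetate, 4 (E)-3-iodobut-2-enal
Product: 9 (2E,6R,7E)-6-hydroxy-8-iodo-4-oxonona-2,7-dien-1-yl acetate, via diisopinocampheylboron dienolate 8 (not isolated)
Conditions: (−)-Ipc2BCl (1.3 equiv), Et3N (1.5 equiv), Et2O, 0 °C; 4, −78 to −20 °C; H2O2, MeOH, pH 7 buffer, 0 °C
Reagents that add atoms: none
Why: Reagent-controlled boron aldol (Paterson type): the methyl side of the enone is enolised kinetically and the Ipc ligands of the (−)-reagent shield one enal face, setting C6 as R in the sense established for methyl ketone enolates with enals (about 80–90% ee expected, to be raised by recrystallising triol 10).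

Step 5
Reactants: 9 (2E,6R,7E)-6-hydroxy-8-iodo-4-oxonona-2,7-dien-1-yl acetate
Product: 10 (2E,4S,6R,7E)-8-iodo-4-methylnona-2,7-diene-1,4,6-triol
Conditions: MeMgBr (6 equiv), CH2Cl2/Et2O, −78 to 0 °C; aq NH4Cl
Reagents that add atoms: methylmagnesium bromide, C[Mg]Br
Why: Grignard 1,2-addition under 1,3-induction: the C6 magnesium alkoxide chelates the ketone and methyl attacks the half-chair axially (the polar non-chelate model predicts the same face), which sets C8 as S (6,8-syn diol), while excess reagent removes the primary acetate so that no allylic ester is present in step 7.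

Step 6
Reactants: 11 2-methylpenta-1,4-diene
Product: 12 2-methyl-2-(prop-2-en-1-yl)oxirane (racemic)
Conditions: mCPBA (1.0 equiv), NaHCO3, CH2Cl2, 0 °C
Reagents that add atoms: 3-chloroperoxybenzoic acid, O=C(OO)c1cccc(Cl)c1
Why: In this Prilezhaev epoxidation the 1,1-disubstituted alkene reacts about twenty times faster than the monosubstituted one, and the new centre need not be controlled because it is erased in step 9.

Step 7
Reactants: 12 2-methyl-2-(prop-2-en-1-yl)oxirane, 10 (2E,4S,6R,7E)-8-iodo-4-methylnona-2,7-diene-1,4,6-triol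
Product: 14 (2E,4S,6R,7E)-4,8-dimethyl-11-(2-methyloxiran-2-yl)undeca-2,7-diene-1,4,6-triol, via B-alkyl-9-BBN adduct 13 (not isolated)
Conditions: 12 (1.5 equiv), 9-BBN, THF, 0 °C to rt; 10, PdCl2(dppf) (5 mol %), AsPh3 (5 mol %), Cs2CO3 (3 equiv), DMF/H2O, rt
Reagents that add atoms: none
Why: B-alkyl Suzuki–Miyaura coupling: 9-BBN adds anti-Markovnikov to the terminal alkene without touching the oxirane, and zerovalent palladium joins it to the vinyl iodide with retention, giving the E C5=C10 alkene while the free hydroxyls are tolerated.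

Step 8
Reactants: 14 (2E,4S,6R,7E)-4,8-dimethyl-11-(2-methyloxiran-2-yl)undeca-2,7-diene-1,4,6-triol
Product: 15 (2E,4S,6R,7E)-4-hydroxy-4,8-dimethyl-11-(2-methyloxiran-2-yl)undeca-2,7-diene-1,6-diyl diacetate
Conditions: Ac2O (2.5 equiv), pyridine, DMAP (5 mol %), CH2Cl2, 0 °C to rt
Reagents that add atoms: acetic anhydride, CC(=O)OC(C)=O
Why: DMAP-catalysed acylation takes the primary and secondary allylic alcohols but not the tertiary C8–OH, so one operation installs both the final C6 acetate and the C12 leaving group.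

Step 9
Reactants: 15 (2E,4S,6R,7E)-4-hydroxy-4,8-dimethyl-11-(2-methyloxiran-2-yl)undeca-2,7-diene-1,6-diyl diacetate
Product: 18 (1R,3S,4S,4aR,8S,8aS)-4-ethenyl-3-hydroxy-8-(hydroxymethyl)-3,4a,8-trimethyldecahydronaphthalen-1-yl acetate, via β-titanoxy tertiary radical 16 (not isolated), via secondary alkyltitanium 17 (not isolated)
Conditions: Cp2TiCl2 (0.3 equiv), Mn dust (6 equiv), 2,4,6-collidine·HCl (2.5 equiv), degassed THF (5 mM, syringe-pump addition of 15), rt; aq NaH2PO4
Reagents that add atoms: none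
Why: Proposed new method: Cp2TiCl opens the 2,2-disubstituted oxirane homolytically to tertiary radical 16, which closes ring A 6-endo on C5=C10 and then ring B 6-exo on C9=C11 through a chair–chair array in which H6 eclipses the C10 methyl (A1,3 strain) and the C6 acetate, C8 hydroxyl, CH2O–Ti group and alkenyl arm are all equatorial, so that C4 (S), C5 (S), C10 (R) and C9 (S) follow from C6 and C8, after which a second Cp2TiCl captures the C11 radical and alkyltitanium 17 loses its β-acetate to leave the vinyl group; the closest known reaction types are the titanocene-catalysed epoxypolyene radical cyclisation (Nugent–RajanBabu opening) and the Cp2TiCl-induced β-acetoxy elimination that turns glycosyl radicals into glycals, and the termination is the radical counterpart of allylsilane-terminated cationic polyene cyclisation.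

Step 10
Reactants: 18 (1R,3S,4S,4aR,8S,8aS)-4-ethenyl-3-hydroxy-8-(hydroxymethyl)-3,4a,8-trimethyldecahydronaphthalen-1-yl acetate, 19 2-chlorobuta-1,3-diene (chloroprene)
Product: 21 (1R,3S,4S,4aR,8S,8aS)-3-hydroxy-8-(hydroxymethyl)-3,4a,8-trimethyl-4-(3-methylidenepent-4-en-1-yl)decahydronaphthalen-1-yl acetate (target), via B-alkyl-9-BBN adduct 20 (not isolated)
Conditions: 9-BBN (4 equiv), THF, rt; 3 M aq K3PO4; 19 (3 equiv), Pd(OAc)2 (5 mol %), SPhos (10 mol %), THF, 40 °C
Reagents that add atoms: none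
Why: Hydroboration and B-alkyl Suzuki–Miyaura coupling: boron goes to the unhindered terminal C12, which stays nucleophilic so the 8-OH cannot close an ether onto it, and the activated vinyl chloride couples at C13 under conditions that spare the hindered acetate and touch no stereocentre.

## Compound list
1 | but-2-yn-1-ol | CC#CCO | starting material
2 | (E)-alkenylzirconocene chloride of the O-diisobutylaluminated alkynol | C/C(=C\CO[Al](CC(C)C)CC(C)C)[Zr](Cl)(C1C=CC=C1)C1C=CC=C1 | intermediate
3 | (E)-3-iodobut-2-en-1-ol | I/C(C)=C/CO | intermediate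
4 | (E)-3-iodobut-2-enal | I/C(C)=C/C=O | intermediate
5 | but-3-en-2-one | CC(=O)C=C | starting material
6 | allyl acetate | C=CCOC(C)=O | starting material
7 | (E)-4-oxopent-2-en-1-yl acetate | CC(=O)/C=C/COC(C)=O | intermediate
8 | diisopinocampheylboron dienolate of 7 | C=C(OB([C@@H]1C[C@@H]2C[C@H]([C@H]1C)C2(C)C)[C@@H]1C[C@@H]2C[C@H]([C@H]1C)C2(C)C)/C=C/COC(C)=O | intermediate
9 | (2E,6R,7E)-6-hydroxy-8-iodo-4-oxonona-2,7-dien-1-yl acetate | I/C(C)=C/[C@H](O)CC(=O)/C=C/COC(C)=O | intermediate
10 | (2E,4S,6R,7E)-8-iodo-4-methylnona-2,7-diene-1,4,6-triol | I/C(C)=C/[C@H](O)C[C@](C)(O)/C=C/CO | intermediate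
11 | 2-methylpenta-1,4-diene | C=CCC(C)=C | starting material
12 | 2-methyl-2-(prop-2-en-1-yl)oxirane, racemic | C=CCC1(C)CO1 | intermediate
13 | 9-[3-(2-methyloxiran-2-yl)propyl]-9-borabicyclo[3.3.1]nonane | CC1(CCCB2C3CCCC2CCC3)CO1 | intermediate
14 | (2E,4S,6R,7E)-4,8-dimethyl-11-(2-methyloxiran-2-yl)undeca-2,7-diene-1,4,6-triol | CC1(CCC/C(C)=C/[C@H](O)C[C@](C)(O)/C=C/CO)CO1 | intermediate
15 | (2E,4S,6R,7E)-4-hydroxy-4,8-dimethyl-11-(2-methyloxiran-2-yl)undeca-2,7-diene-1,6-diyl diacetate | CC1(CCC/C(C)=C/[C@H](OC(C)=O)C[C@](C)(O)/C=C/COC(C)=O)CO1 | intermediate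
16 | C4 tertiary radical bearing CH2O–TiCp2Cl | C[C](CO[Ti](Cl)(C1C=CC=C1)C1C=CC=C1)CCC/C(C)=C/[C@H](OC(C)=O)C[C@](C)(O)/C=C/COC(C)=O | intermediate
17 | bicyclic C11 alkyltitanium with β-acetate at C12 | CC(=O)OCC([Ti](Cl)(C1C=CC=C1)C1C=CC=C1)[C@H]1[C@]2(C)CCC[C@](C)(CO[Ti](Cl)(C3C=CC=C3)C3C=CC=C3)[C@H]2[C@H](OC(C)=O)C[C@]1(C)O | intermediate
18 | (1R,3S,4S,4aR,8S,8aS)-4-ethenyl-3-hydroxy-8-(hydroxymethyl)-3,4a,8-trimethyldecahydronaphthalen-1-yl acetate | C=C[C@H]1[C@]2(C)CCC[C@](C)(CO)[C@H]2[C@H](OC(C)=O)C[C@]1(C)O | intermediate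
19 | 2-chlorobuta-1,3-diene | C=CC(Cl)=C | starting material
20 | C12 B-alkyl-9-BBN adduct of 18 | C1CC2CCCC(C1)B2CC[C@H]1[C@]2(C)CCC[C@](C)(CO)[C@H]2[C@H](OC(C)=O)C[C@]1(C)O | intermediate
21 | (1R,3S,4S,4aR,8S,8aS)-3-hydroxy-8-(hydroxymethyl)-3,4a,8-trimethyl-4-(3-methylidenepent-4-en-1-yl)decahydronaphthalen-1-yl acetate (6-O-acetylandalusol) | C=CC(=C)CC[C@H]1[C@]2(C)CCC[C@](C)(CO)[C@H]2[C@H](OC(C)=O)C[C@]1(C)O | target

## Step count and risks
Total steps: 10. Longest linear sequence: 8 (steps 1, 2, 4, 5, 7, 8, 9, 10). No protecting groups are used.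

**Step 9 (most at risk).**
- The 6-exo closure joins a tertiary radical to a hindered alkene that is only weakly activated.
- Radical 16 may disproportionate to an allylic alcohol before ring A closes.
- A cis ring fusion can compete with the trans fusion.
- The bulky Cp2TiCl must still reach the C11 radical.

The fallback sets out from 15. Zerovalent-palladium allylic substitution (Pd(PPh3)4, PhSO2Na, THF/MeOH, rt) at the faster-ionising primary acetate gives (2E,4S,6R,7E)-4-hydroxy-4,8-dimethyl-11-(2-methyloxiran-2-yl)-1-(phenylsulfonyl)undeca-2,7-dien-6-yl acetate F4. Opening its oxirane with Cp2TiCl then ends by radical addition–fragmentation. The sulfone lowers the acceptor LUMO, and the C11 radical expels the sulfonyl radical by itself, so no carbon–titanium bond is needed. This path comes back to the route at 18.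

**Step 4.**
- Methyl ketone Ipc2B enolates give only moderate ee.
- The β-iodo enal is sensitive to amine.
- The absolute sense must be confirmed at 9 by Mosher ester analysis; (+)-Ipc2BCl is equally available if it proves reversed.

The fallback sets out from 4 and replaces reagent control by an auxiliary acetate aldol.
- The doubly deprotonated (R)-2-hydroxy-1,2,2-triphenylethyl acetate (LDA, MgBr2, below −100 °C) adds to 4. It gives (1R)-2-hydroxy-1,2,2-triphenylethyl (3R,4E)-3-hydroxy-5-iodohex-4-enoate F1, which can be purified by crystallisation.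
- Me(MeO)NH·HCl/AlMe3 converts F1 into (3R,4E)-3-hydroxy-5-iodo-N-methoxy-N-methylhex-4-enamide F2.
- The (E)-3-oxidoprop-1-enyl organometallic is made from (E)-3-(tributylstannyl)prop-2-en-1-ol with n-BuLi (2 equiv), then CeCl3. It adds to F2 to give (2E,6R,7E)-1,6-dihydroxy-8-iodonona-2,7-dien-4-one F3.
- MeMgBr, used as in step 5, brings this path back to the route at 10.

**Step 10.** Chloroprene is a sluggish vinyl chloride that also polymerises, and the product diene is sensitive. The fallback sets out from 20 and builds the diene stepwise.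
- Coupling 20 with 2-bromoprop-2-en-1-ol under the same palladium conditions gives (1R,3S,4S,4aR,8S,8aS)-3-hydroxy-8-(hydroxymethyl)-4-[3-(hydroxymethyl)but-3-en-1-yl]-3,4a,8-trimethyldecahydronaphthalen-1-yl acetate F5.
- MnO2 oxidises only the allylic alcohol of F5, giving (1R,3S,4S,4aR,8S,8aS)-4-(3-formylbut-3-en-1-yl)-3-hydroxy-8-(hydroxymethyl)-3,4a,8-trimethyldecahydronaphthalen-1-yl acetate F6.
- Wittig methylenation of F6 (Ph3PCH3Br, KHMDS, excess, −78 °C) comes back to the route at 21.

## Further compounds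
F1 | step 4 | (1R)-2-hydroxy-1,2,2-triphenylethyl (3R,4E)-3-hydroxy-5-iodohex-4-enoate | I/C(C)=C/[C@H](O)CC(=O)O[C@H](c1ccccc1)C(O)(c1ccccc1)c1ccccc1
F2 | step 4 | (3R,4E)-3-hydroxy-5-iodo-N-methoxy-N-methylhex-4-enamide | I/C(C)=C/[C@H](O)CC(=O)N(C)OC
F3 | step 4 | (2E,6R,7E)-1,6-dihydroxy-8-iodonona-2,7-dien-4-one | I/C(C)=C/[C@H](O)CC(=O)/C=C/CO
F4 | step 9 | (2E,4S,6R,7E)-4-hydroxy-4,8-dimethyl-11-(2-methyloxiran-2-yl)-1-(phenylsulfonyl)undeca-2,7-dien-6-yl acetate | CC1(CCC/C(C)=C/[C@H](OC(C)=O)C[C@](C)(O)/C=C/CS(=O)(=O)c2ccccc2)CO1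
F5 | step 10 | (1R,3S,4S,4aR,8S,8aS)-3-hydroxy-8-(hydroxymethyl)-4-[3-(hydroxymethyl)but-3-en-1-yl]-3,4a,8-trimethyldecahydronaphthalen-1-yl acetate | C=C(CO)CC[C@H]1[C@]2(C)CCC[C@](C)(CO)[C@H]2[C@H](OC(C)=O)C[C@]1(C)O
F6 | step 10 | (1R,3S,4S,4aR,8S,8aS)-4-(3-formylbut-3-en-1-yl)-3-hydroxy-8-(hydroxymethyl)-3,4a,8-trimethyldecahydronaphthalen-1-yl acetate | C=C(C=O)CC[C@H]1[C@]2(C)CCC[C@](C)(CO)[C@H]2[C@H](OC(C)=O)C[C@]1(C)O
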